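The cyclohexane (C1 CHEt, C2 CHMe, C3 CHAr, C4 CHMe, C5 CHAr, C6 spiro) is cut at C3–C4 and C5–C6. Exploited features: C3 and C5 are benzylic to trimethoxyphenyl rings B and C, C4–C5 plus ring C is an intact asarone unit, and C6 is the former ipso carbon, para to oxygen, of dienone ring A. In one operation a C3 cation adds α-asarone and the resulting C5 cation is captured by C6 of a free phenol: two C–C bonds and four stereocentres (C3–C6), relayed from C1/C2. The precursor is an open-chain phenolic diaryl carbinol whose C1/C2 pair stems from one dual-catalytic allylation.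

Key step: step 6

Assumption: 4-hydroxy-2,5-dimethoxybenzaldehyde (1) is taken as a catalogue compound. The locants C1–C6 and ring letters A–C defined above are used throughout.

Step 1
Reactants: 1 4-hydroxy-2,5-dimethoxybenzaldehyde
Product: 2 4-(benzyloxy)-2,5-dimethoxybenzaldehyde
Conditions: BnBr, K2CO3, DMF, rt
Reagents that add atoms: benzyl bromide, BrCc1ccccc1
Why: Williamson ether synthesis on the only acidic OH masks the ring A phenol as a group that the later hydrogenation removes at no extra step, and no stereocentre is involved.

Step 2
Reactants: 2 4-(benzyloxy)-2,5-dimethoxybenzaldehyde; 3 vinylmagnesium bromide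
Product: 4 (±)-1-[4-(benzyloxy)-2,5-dimethoxyphenyl]prop-2-en-1-ol
Conditions: THF, −20 → 0 °C; aq. NH4Cl
Reagents that add atoms: none
Why: Grignard 1,2-addition to the aldehyde gives the branched allylic alcohol as a racemate, which suffices because the next step is enantioconvergent.

Step 3
Reactants: 4 (±)-1-[4-(benzyloxy)-2,5-dimethoxyphenyl]prop-2-en-1-ol; 5 propanal
Product: 6 (2S,3R)-3-[4-(benzyloxy)-2,5-dimethoxyphenyl]-2-methylpent-4-enal (2,3-syn)
Conditions: [Ir(cod)Cl]2 (3 mol %), BINOL-derived phosphoramidite–olefin ligand (12 mol %, antipode giving 3R), (R)-2-{bis[3,5-bis(trifluoromethyl)phenyl](trimethylsilyloxy)methyl}pyrrolidine (10 mol %), (MeO)2P(O)OH (50 mol %), 5 (3 equiv), DCE, rt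
Reagents that add atoms: none
Why: In this stereodivergent dual catalysis (branched-selective iridium allylic substitution merged with enamine catalysis), the ligand sets the benzylic centre C1 (3R) after ionisation of either carbinol enantiomer and the (R)-prolinol ether shields one enamine face to set C2 (2S), so the syn pair is chosen by catalyst pairing and not by substrate bias.

Step 4
Reactants: 6 (2S,3R)-3-[4-(benzyloxy)-2,5-dimethoxyphenyl]-2-methylpent-4-enal
Product: 7 (2S,3R)-3-(4-hydroxy-2,5-dimethoxyphenyl)-2-methylpentanal
Conditions: H2 (1 atm), 10% Pd/C, EtOAc, rt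
Reagents that add atoms: none
Why: Heterogeneous catalytic hydrogenation saturates the monosubstituted alkene to the C1 ethyl group and cleaves the benzyl ether by hydrogenolysis in the same operation, while the aliphatic aldehyde and the C1 and C2 centres should persist under neutral conditions.

Step 5
Reactants: 7 (2S,3R)-3-(4-hydroxy-2,5-dimethoxyphenyl)-2-methylpentanal; 8 1-bromo-2,4,5-trimethoxybenzene
Product: 10 (2S,3R)-3-(4-hydroxy-2,5-dimethoxyphenyl)-2-methyl-1-(2,4,5-trimethoxyphenyl)pentan-1-ol (both carbinol epimers), via aryllithium 9 (not isolated)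
Conditions: 8 + n-BuLi (2.3 equiv each), THF, −78 °C; then 7, −78 °C; aq. NH4Cl
Reagents that add atoms: none
Why: Bromine–lithium exchange and 1,2-addition of the aryllithium at low temperature (the first equivalent is spent on the phenol) should outrun enolisation at C2, and the new carbinol centre needs no control because ionisation in step 6 erases it.

Step 6
Reactants: 10 (2S,3R)-3-(4-hydroxy-2,5-dimethoxyphenyl)-2-methyl-1-(2,4,5-trimethoxyphenyl)pentan-1-ol; 11 α-asarone, (E)-1,2,4-trimethoxy-5-(prop-1-enyl)benzene
Product: 14 tatanan B, via C3 benzylic cation 12 (not isolated), via C5 benzylic cation 13 (not isolated)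
Conditions: 11 (3 equiv), (PhO)2P(O)OH (10 mol %), CH2Cl2/HFIP 4:1, 4 Å MS, −40 → −10 °C, slow addition of 10; Et3N quench
Reagents that add atoms: none
Why: Proposed new method: the acid ionises the C3 carbinol of 10 to benzylic cation 12, C4 of α-asarone adds to it to give benzylic cation 13, and C6 of ring A (para to OH, ortho to OMe) attacks C5 with loss of the phenolic proton to give the dienone; the closest known reaction types are the diastereoselective SN1 alkylation of α-branched benzylic cations by π-nucleophiles, the formal [3+2] addition of benzylic cations to styrenes and the intramolecular ipso-Friedel–Crafts dearomatisation of phenols, which have not been merged into a [4+2] annulation. The cyclohexane closes in the spiro mode (Ar1-6, 6-exo with respect to the arene π bond) through a chair with Et, ring B, C4-Me and ring C equatorial and only C2-Me axial. C3 is controlled by C2, because 1,3-allylic strain with the ortho-OMe of ring B holds C2–H in the cation plane, so asarone enters on the methyl face, anti to the CH(Et)Ar branch, and the same alignment keeps C2–H orthogonal to the empty orbital and protects C2 from E1 epimerisation. C4 follows from the open transition state with C5 anti to ring B and the methyl in the less crowded sector, the wrong epimer (which could close only with a 1,3-diaxial Me/Me contact) being expected to drain to the C4=C5 styrene and re-enter by protonation, and C5 places ring C equatorial in the chair. C6 is fixed by the rotamer about C1–C6, in which the OMe-bearing ortho carbon stays syn to C1–H and becomes equatorial while the ortho CH becomes axial beside the axial C2-Me, the other rotamer eclipsing OMe with the C2 branch and pushing it under the ring. The step needs alkene capture and ipso closure to win over indane formation at the ortho CH of rings A and B and over asarone oligomerisation, and this is secured by the nucleophilicity order (asarone C4 and the doubly activated C6 against singly activated ortho CH), by the fact that ipso closure at the C3 stage would need a four-membered ring, by the free OH whose proton loss makes only the ring A ipso attack irreversible, and by slow addition of 10 to excess asarone under an acid that ionises the carbinol faster than it protonates a styrene.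

Compound list
1 | 4-hydroxy-2,5-dimethoxybenzaldehyde | O=Cc1cc(OC)c(O)cc1OC | starting material
2 | 4-(benzyloxy)-2,5-dimethoxybenzaldehyde | O=Cc1cc(OC)c(OCc2ccccc2)cc1OC | intermediate
3 | vinylmagnesium bromide | C=C[Mg]Br | starting material
4 | (±)-1-[4-(benzyloxy)-2,5-dimethoxyphenyl]prop-2-en-1-ol | C=CC(O)c1cc(OC)c(OCc2ccccc2)cc1OC | intermediate
5 | propanal | CCC=O | starting material
6 | (2S,3R)-3-[4-(benzyloxy)-2,5-dimethoxyphenyl]-2-methylpent-4-enal | C=C[C@@H](c1cc(OC)c(OCc2ccccc2)cc1OC)[C@H](C)C=O | intermediate
7 | (2S,3R)-3-(4-hydroxy-2,5-dimethoxyphenyl)-2-methylpentanal | CC[C@@H](c1cc(OC)c(O)cc1OC)[C@H](C)C=O | intermediate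
8 | 1-bromo-2,4,5-trimethoxybenzene | COc1cc(OC)c(OC)cc1Br | starting material
9 | (2,4,5-trimethoxyphenyl)lithium | [Li]c1cc(OC)c(OC)cc1OC | intermediate
10 | (2S,3R)-3-(4-hydroxy-2,5-dimethoxyphenyl)-2-methyl-1-(2,4,5-trimethoxyphenyl)pentan-1-ol, carbinol centre unassigned (both epimers) | CC[C@@H](c1cc(OC)c(O)cc1OC)[C@H](C)C(O)c1cc(OC)c(OC)cc1OC | intermediate
11 | α-asarone, (E)-1,2,4-trimethoxy-5-(prop-1-enyl)benzene | C/C=C/c1cc(OC)c(OC)cc1OC | starting material
12 | C3 benzylic cation from 10 | CC[C@@H](c1cc(OC)c(O)cc1OC)[C@H](C)[CH+]c1cc(OC)c(OC)cc1OC | intermediate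
13 | C5 benzylic cation after addition of 11 (productive C4 epimer drawn) | CC[C@@H](c1cc(OC)c(O)cc1OC)[C@H](C)[C@H](c1cc(OC)c(OC)cc1OC)[C@@H](C)[CH+]c1cc(OC)c(OC)cc1OC | intermediate
14 | tatanan B, (1R,2S,3S,4R,5R,6S) in the locants used here | CC[C@@H]1[C@H](C)[C@H](c2cc(OC)c(OC)cc2OC)[C@@H](C)[C@H](c2cc(OC)c(OC)cc2OC)[C@]12C=C(OC)C(=O)C=C2OC | target

Total step count: 6. Longest linear sequence: 6 (1 → 2 → 4 → 6 → 7 → 10 → 14).

Steps most likely to fail

1. Step 6 (Proposed new method). Several processes could divert the cascade:
- The C3 cation may close onto the ortho position of ring A or lose a proton before the alkene arrives.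
- Asarone may oligomerise under the acid.
- The C4 topicity of the intermolecular bond formation may be poor.
- The dienone may re-open under acid and drift to Friedel–Crafts products.

The fallback separates the two bond formations and uses known chemistry. It sets out from 10. Carbinol 10 is ionised with catalytic Bi(OTf)3 in MeNO2 in the presence of the much more nucleophilic (Z)-trimethylsilyl enol ether of 1-(2,4,5-trimethoxyphenyl)propan-1-one F1, which is made from the commercial ketone with TMSOTf and Et3N. This is the established diastereoselective SN1 alkylation of an α-branched benzylic cation. It should give the (2R,3S,4S,5R)-5-(4-hydroxy-2,5-dimethoxyphenyl)-2,4-dimethyl-1,3-bis(2,4,5-trimethoxyphenyl)heptan-1-one F2, whose C4 centre can be adjusted by base equilibration. NaBH4 in MeOH reduces it to the corresponding heptan-1-ol F3. Catalytic acid in HFIP then closes C5–C6 by intramolecular ipso-Friedel–Crafts dearomatisation of the phenol, and the route is rejoined at 14.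

2. Step 3. The very electron-rich, ortho-substituted carbinol may ionise without iridium. That would cause loss of enantiocontrol at C1 and attack at the unsubstituted allyl terminus. The ortho-OMe may also slow formation of the allyl-iridium species. The fallback sets out from 4.
- Solvolysis in propionic acid with catalytic acid proceeds with allylic transposition to the conjugated (E)-3-[4-(benzyloxy)-2,5-dimethoxyphenyl]prop-2-enyl propanoate F4.
- An enantioselective ester enolate Claisen rearrangement follows, run through a chiral boron enolate made from a stilbenediamine bis-sulfonamide bromoborane and a tertiary amine. The amine/solvent pair sets the enolate geometry so that the chair gives the syn product. This gives (2S,3R)-3-[4-(benzyloxy)-2,5-dimethoxyphenyl]-2-methylpent-4-enoic acid F5.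
- LiAlH4 gives (2S,3R)-3-[4-(benzyloxy)-2,5-dimethoxyphenyl]-2-methylpent-4-en-1-ol F6, and DMP oxidation returns to the route at 6.

3. Step 5. The basic aryllithium may enolise the aldehyde and erode C2, and aggregation of the lithium phenoxide may stall the addition. The fallback changes the order of events so that the organolithium meets no acidic proton. It sets out from 6, which is treated with aryllithium 9 (1.1 equiv, THF, −78 °C). This gives (2S,3R)-3-[4-(benzyloxy)-2,5-dimethoxyphenyl]-2-methyl-1-(2,4,5-trimethoxyphenyl)pent-4-en-1-ol F7. Hydrogenation (H2, Pd/C, EtOAc, solid NaHCO3 to suppress loss of the benzylic OH) then saturates the vinyl group and removes the benzyl ether, and the route is rejoined at 10.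

Further compounds
F1 | step 6 | (Z)-trimethyl{[1-(2,4,5-trimethoxyphenyl)prop-1-en-1-yl]oxy}silane | C/C=C(\O[Si](C)(C)C)c1cc(OC)c(OC)cc1OC
F2 | step 6 | (2R,3S,4S,5R)-5-(4-hydroxy-2,5-dimethoxyphenyl)-2,4-dimethyl-1,3-bis(2,4,5-trimethoxyphenyl)heptan-1-one | CC[C@@H](c1cc(OC)c(O)cc1OC)[C@H](C)[C@H](c1cc(OC)c(OC)cc1OC)[C@@H](C)C(=O)c1cc(OC)c(OC)cc1OC
F3 | step 6 | (2R,3S,4S,5R)-5-(4-hydroxy-2,5-dimethoxyphenyl)-2,4-dimethyl-1,3-bis(2,4,5-trimethoxyphenyl)heptan-1-ol (carbinol epimers) | CC[C@@H](c1cc(OC)c(O)cc1OC)[C@H](C)[C@H](c1cc(OC)c(OC)cc1OC)[C@@H](C)C(O)c1cc(OC)c(OC)cc1OC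
F4 | step 3 | (E)-3-[4-(benzyloxy)-2,5-dimethoxyphenyl]prop-2-enyl propanoate | CCC(=O)OC/C=C/c1cc(OC)c(OCc2ccccc2)cc1OC
F5 | step 3 | (2S,3R)-3-[4-(benzyloxy)-2,5-dimethoxyphenyl]-2-methylpent-4-enoic acid | C=C[C@@H](c1cc(OC)c(OCc2ccccc2)cc1OC)[C@H](C)C(=O)O
F6 | step 3 | (2S,3R)-3-[4-(benzyloxy)-2,5-dimethoxyphenyl]-2-methylpent-4-en-1-ol | C=C[C@@H](c1cc(OC)c(OCc2ccccc2)cc1OC)[C@H](C)CO
F7 | step 5 | (2S,3R)-3-[4-(benzyloxy)-2,5-dimethoxyphenyl]-2-methyl-1-(2,4,5-trimethoxyphenyl)pent-4-en-1-ol (carbinol epimers) | C=C[C@@H](c1cc(OC)c(OCc2ccccc2)cc1OC)[C@H](C)C(O)c1cc(OC)c(OC)cc1OC
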